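**Retrosynthetic overview**

- The bond between tetralone C4 and naphthalene C1' is cut as in the presumed biogenesis: a 4-hydroxytetralone loses water to an ortho-quinone methide, which is captured by the para carbon of a 5-oxygenated 1-naphthol.
- The only ring built is the carbocycle of the tetralone half: hydroquinone 1 + succinic anhydride 2 → bicyclic diketone 3 (a succinyl-type annulation onto a benzenoid ring), then mono-reduction to carbinol 4.
- Naphthalene half (both rings bought): naphthalene-1,5-diol 5 → monomethyl ether 6 → silyl ether 7.
- Key step: 4 → ortho-quinone methide 8, enantioselective para-arylation by 7 under a chiral Brønsted acid → silyl ether 9 → target 10 in the same flask. The single stereocentre is set in the C–C bond-forming event.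

Assumption: the target is the (R)-enantiomer at C4 of the tetralone (CIP analysis of the given SMILES). The facial sense of the chiral acid in step 5 is not predictable with certainty and must be confirmed on the first run; whichever hand of the acid delivers the drawn enantiomer is used.

**Step 1**
Reactants: 1 hydroquinone (benzene-1,4-diol); 2 succinic anhydride (oxolane-2,5-dione)
Product: 3 5,8-dihydroxy-2,3-dihydronaphthalene-1,4-dione (2,3-dihydronaphthazarin)
Conditions: AlCl3–NaCl melt (5:1 w/w, reaction medium), 180–190 °C, 5 min; then ice, aq HCl, 90 °C
Reagents that add atoms: none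
Why: Double Friedel–Crafts acylation (intermolecular, then ring-closing ortho to the second hydroxyl), the succinic anhydride variant of the classical melt synthesis of naphthazarin and quinizarin; the product is the stable diketo tautomer of naphthalene-1,4,5,8-tetrol and no stereocentre is formed.

**Step 2**
Reactants: 3 5,8-dihydroxy-2,3-dihydronaphthalene-1,4-dione
Product: 4 (±)-4,5,8-trihydroxy-3,4-dihydronaphthalen-1(2H)-one
Conditions: NaBH4 (0.5 equiv), EtOH–THF, −20 °C, 30 min; then H2O
Reagents that add atoms: none
Why: Borohydride 1,2-reduction of one of two equivalent chelated aryl ketones, stopped at the mono-carbinol by substoichiometric hydride at low temperature (the same desymmetrising reduction that converts 2,3-dihydrojuglone into isosclerone); the carbinol centre is racemic on purpose because it is erased in step 5.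

**Step 3**
Reactants: 5 naphthalene-1,5-diol
Product: 6 5-methoxynaphthalen-1-ol
Conditions: MeI (1.0 equiv), K2CO3 (1.0 equiv), acetone, reflux; chromatography (5 recovered and recycled)
Reagents that add atoms: iodomethane, CI
Why: Williamson ether synthesis on a C2-symmetric diol, so only one mono-ether is possible and it is separated from diol and diether by polarity; no stereocentre.

**Step 4**
Reactants: 6 5-methoxynaphthalen-1-ol
Product: 7 triisopropyl[(5-methoxynaphthalen-1-yl)oxy]silane
Conditions: TIPSCl (1.2 equiv), imidazole (2 equiv), DMF, rt
Reagents that add atoms: chlorotriisopropylsilane, CC(C)[Si](Cl)(C(C)C)C(C)C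
Why: Standard imidazole-mediated O-silylation; the bulky silyl group removes the O–H that would steer a Brønsted acid catalyst to the ortho carbon C2 and screens both C2 and its own peri carbon C8, leaving C4 as the reactive site.

**Step 5**
Reactants: 4 (±)-4,5,8-trihydroxy-3,4-dihydronaphthalen-1(2H)-one; 7 triisopropyl[(5-methoxynaphthalen-1-yl)oxy]silane
Product: 10 (R)-5,8-dihydroxy-4-(4-hydroxy-8-methoxynaphthalen-1-yl)-3,4-dihydronaphthalen-1(2H)-one, via ortho-quinone methide 8 (not isolated), via silyl ether 9 (not isolated)
Conditions: 4 (1 equiv), 7 (2 equiv), 1,1,1-trifluoro-N-[4-oxido-2,6-bis(2,4,6-triisopropylphenyl)dinaphtho[2,1-d:1',2'-f][1,3,2]dioxaphosphepin-4-yl]methanesulfonamide (10 mol%, the enantiomer that leads to (R)-9), 4 Å MS, CH2Cl2, −30 → 0 °C; then Bu4NF/AcOH (1:1), THF, 0 °C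
Reagents that add atoms: none
Why: Proposed new method: the strong chiral acid ionises the ortho-hydroxybenzylic alcohol of 4 (loss of water) to ortho-quinone methide 8, held as a hydrogen-bonded ion pair, and 7, reacting like an extended silyl dienol ether, attacks the methide carbon through C4 (para to OSi; 1,5-dialkoxynaphthalenes take electrophiles at C4 despite the peri alkoxy group) on the face left open by the chiral anion, which sets the (R) centre enantioconvergently from racemic 4 before rearomatisation to 9 and fluoride desilylation; the closest known reactions are chiral phosphoric acid and N-triflylphosphoramide catalysed enantioselective Friedel–Crafts and cycloaddition reactions of in situ generated ortho-quinone methides with indoles, naphthols and non-hydrogen-bonding styrenes, and the ring of 8 holds C3 anti to the methide carbonyl, which blocks the 1,5-hydrogen shift that normally drains alkyl ortho-quinone methides.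

**Compound list**

1 | hydroquinone (benzene-1,4-diol) | Oc1ccc(O)cc1 | starting material
2 | succinic anhydride (oxolane-2,5-dione) | O=C1CCC(=O)O1 | starting material
3 | 5,8-dihydroxy-2,3-dihydronaphthalene-1,4-dione | O=C1CCC(=O)c2c(O)ccc(O)c12 | intermediate
4 | (±)-4,5,8-trihydroxy-3,4-dihydronaphthalen-1(2H)-one | O=C1CCC(O)c2c(O)ccc(O)c12 | intermediate
5 | naphthalene-1,5-diol | Oc1cccc2c(O)cccc12 | starting material
6 | 5-methoxynaphthalen-1-ol | COc1cccc2c(O)cccc12 | intermediate
7 | triisopropyl[(5-methoxynaphthalen-1-yl)oxy]silane | COc1cccc2c(O[Si](C(C)C)(C(C)C)C(C)C)cccc12 | intermediate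
8 | 8-hydroxy-2,3-dihydronaphthalene-1,5-dione (ortho-quinone methide, not isolated) | O=C1CCC=C2C(=O)C=CC(O)=C12 | intermediate
9 | (R)-5,8-dihydroxy-4-{8-methoxy-4-[(triisopropylsilyl)oxy]naphthalen-1-yl}-3,4-dihydronaphthalen-1(2H)-one (not isolated) | COc1cccc2c(O[Si](C(C)C)(C(C)C)C(C)C)ccc([C@H]3CCC(=O)c4c(O)ccc(O)c43)c12 | intermediate
10 | (R)-5,8-dihydroxy-4-(4-hydroxy-8-methoxynaphthalen-1-yl)-3,4-dihydronaphthalen-1(2H)-one | COc1cccc2c(O)ccc([C@H]3CCC(=O)c4c(O)ccc(O)c43)c12 | target

**Step count**

Total steps: 5. Longest linear sequence: 3 (steps 1, 2, 5 or steps 3, 4, 5).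

**Steps most likely to fail and fallbacks**

1. The key coupling (step 5) is the riskiest step. Methide 8 may aromatise to naphthalene-1,4,5-triol before it is captured, 7 may react partly at C8, and the ee may be modest without a hydrogen-bond donor on the arene. The fallback sets out from 6 and returns at 9.
   - para-Bromination of 6 with N-bromosuccinimide in MeCN at 0 °C gives 4-bromo-5-methoxynaphthalen-1-ol F1.
   - Silylation (TIPSCl, imidazole) gives [(4-bromo-5-methoxynaphthalen-1-yl)oxy]triisopropylsilane F2.
   - Bromine–lithium exchange (n-BuLi, THF, −78 °C) and quench with B(OiPr)3 give diisopropyl {8-methoxy-4-[(triisopropylsilyl)oxy]naphthalen-1-yl}boronate F3.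
   - F3 and 4 are joined with (R)-3,3'-dibromo-1,1'-bi-2-naphthol (15 mol%) and 4 Å molecular sieves in PhCF3. The phenol next to the carbinol of 4 binds boron, water is lost to 8 inside the boronate complex, and the aryl group is delivered intramolecularly to C4 under control of the chiral diol (asymmetric boronate addition to ortho-quinone methides). This gives 9, which is desilylated as in step 5.
   - The C–B bond fixes the regiochemistry, and intramolecular delivery outruns aromatisation.

2. The mono-reduction (step 2) may over-reduce to the diol, and 4 is sensitive to acid and air on isolation. The fallback sets out from 1 and returns at 8, with no partial reduction.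
   - 1 is condensed with γ-butyrolactone in the AlCl3–NaCl melt (tandem Friedel–Crafts alkylation–acylation, the arene-plus-butyrolactone tetralone synthesis) to give 5,8-dihydroxy-3,4-dihydronaphthalen-1(2H)-one F4.
   - Oxidation with PhI(OAc)2 in MeCN–H2O gives the acylquinone 6,7-dihydronaphthalene-1,4,5(8H)-trione F5.
   - Under the chiral acid of step 5, F5 tautomerises (quinone to quinone methide) to 8, which is captured by 7 as before.

3. The melt annulation (step 1) may char, give a low yield, or partly dehydrogenate to the quinone. The fallback sets out from 1 and returns at 3.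
   - 1 is condensed with maleic anhydride in the same kind of melt to give 5,8-dihydroxynaphthalene-1,4-dione (naphthazarin) F6, the long-established outcome at the quinone oxidation level.
   - F6 is reduced with SnCl2 in aqueous HCl at reflux to 3, which crystallises as the diketo tautomer.

**Further compounds**

F1 | step 5 | 4-bromo-5-methoxynaphthalen-1-ol | COc1cccc2c(O)ccc(Br)c12
F2 | step 5 | [(4-bromo-5-methoxynaphthalen-1-yl)oxy]triisopropylsilane | COc1cccc2c(O[Si](C(C)C)(C(C)C)C(C)C)ccc(Br)c12
F3 | step 5 | diisopropyl {8-methoxy-4-[(triisopropylsilyl)oxy]naphthalen-1-yl}boronate | COc1cccc2c(O[Si](C(C)C)(C(C)C)C(C)C)ccc(B(OC(C)C)OC(C)C)c12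
F4 | step 2 | 5,8-dihydroxy-3,4-dihydronaphthalen-1(2H)-one | O=C1CCCc2c(O)ccc(O)c12
F5 | step 2 | 6,7-dihydronaphthalene-1,4,5(8H)-trione | O=C1CCCC2=C1C(=O)C=CC2=O
F6 | step 1 | 5,8-dihydroxynaphthalene-1,4-dione (naphthazarin) | O=C1C=CC(=O)c2c(O)ccc(O)c12
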